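**Retrosynthetic overview**
- The target is taken back to its 11,12-di-O-methyl 2-alcohol, and the C7–O–C20 ether to a C7–O–C20(=O) lactone (a 2α-acetoxycarnosol dimethyl ether) that is reduced and re-closed.
- Key disconnection: the 2-oxabicyclo[2.2.2]octene made of C7, O, C20, C10, the aromatic C8=C9 bond and the C5–C6 bridge is cut at C10–C5 and C7–C6. Forward, this is an intramolecular Diels–Alder reaction of an o-quinoid 2-benzopyran-3-one (ring C dearomatised for the moment, diene termini C7 and C10, strap O–C20=O) with the C5=C6 vinyl group. It closes rings A and B together, sets C5, C7 and C10 from C2, and funnels both C10 epimers of its precursor into one product.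
- The pyranone comes from an o-formylarylacetic acid, made from an arylacetic acid dianion and an (S)-epoxide (C10–C1 bond; C2 from (S)-epichlorohydrin, C3–C4 by reverse prenylation).
- The arylacetic acid comes from ortho-lithiation at C9 of an acetal-protected 3,4-dimethoxy-5-isopropylbenzaldehyde plus oxirane, then oxidation; the aldehyde comes from a Negishi isopropylation.
- Ring order: ring C is bought; rings A and B and the lactone bridge form in one step; the lactone bridge is then turned into the ether bridge.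

Key step: step 7

Remark: abietane numbering (C1–C20) is used throughout; the target is read from its SMILES as (2S,5S,7S,10R), the 2α-acetate of 20-deoxocarnosol, and the CIP letter of the side-chain carbinol changes along the route only because substituent priorities change.

Step 1
Reactants: 1 3-bromo-4,5-dimethoxybenzaldehyde; 2 isopropylzinc bromide
Product: 3 3,4-dimethoxy-5-(propan-2-yl)benzaldehyde
Conditions: i-PrZnBr (1.5 equiv), Pd(OAc)2 (1 mol%), CPhos (2 mol%), THF/toluene, rt
Reagents that add atoms: none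
Why: Negishi coupling of a secondary alkylzinc halide with an aryl bromide, in which the biaryl phosphine makes reductive elimination faster than β-hydride elimination (no n-propyl isomer) and the organozinc leaves the aldehyde untouched.

Step 2
Reactants: 3 3,4-dimethoxy-5-(propan-2-yl)benzaldehyde
Product: 4 5-(dimethoxymethyl)-1,2-dimethoxy-3-(propan-2-yl)benzene
Conditions: HC(OMe)3, MeOH, TsOH·H2O (cat.), rt; Et3N quench
Reagents that add atoms: trimethyl orthoformate, COC(OC)OC; methanol, CO
Why: Acid-catalysed acetalisation driven by the orthoformate as water scavenger; the acetal protects C7 and serves as the second directing group for step 3.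

Step 3
Reactants: 4 5-(dimethoxymethyl)-1,2-dimethoxy-3-(propan-2-yl)benzene; 5 oxirane
Product: 7 2-[6-(dimethoxymethyl)-2,3-dimethoxy-4-(propan-2-yl)phenyl]ethan-1-ol, via C9-aryllithium 6 (not isolated)
Conditions: n-BuLi, TMEDA, Et2O, 0 °C; oxirane, −78 °C → rt; H2O
Reagents that add atoms: none
Why: Directed ortho-metalation at the C9–H flanked by the C11 methoxy group and the acetal (two cooperating directors; the C14–H has one director and an isopropyl neighbour), followed by SN2 opening of oxirane by the aryllithium.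

Step 4
Reactants: 7 2-[6-(dimethoxymethyl)-2,3-dimethoxy-4-(propan-2-yl)phenyl]ethan-1-ol
Product: 8 [6-(dimethoxymethyl)-2,3-dimethoxy-4-(propan-2-yl)phenyl]acetic acid
Conditions: TEMPO (cat.), NaOCl (cat.), NaClO2, MeCN/phosphate buffer pH 6.8, 35 °C; cold acidification to pH 5
Reagents that add atoms: sodium chlorite, [Na+].[O-]Cl=O
Why: TEMPO/chlorite oxidation of a primary alcohol to the acid via the aldehyde at near-neutral pH, which the acid-labile acetal and the electron-rich ring should tolerate.

Step 5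
Reactants: 9 (S)-epichlorohydrin; 10 prenylmagnesium chloride
Product: 12 (2S)-2-(2,2-dimethylbut-3-en-1-yl)oxirane, via chlorohydrin 11 (not isolated)
Conditions: THF, −30 → 0 °C; then 2 M NaOH (aq.), rt
Reagents that add atoms: none
Why: The allylic Grignard reagent opens the epoxide at its CH2 terminus through its γ-carbon (SE2′), which makes the C3–C4 bond and the gem-dimethyl carbon with the vinyl group in place, and base then closes the chlorohydrin to the new epoxide without touching the stereocentre that becomes C2.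

Step 6
Reactants: 8 [6-(dimethoxymethyl)-2,3-dimethoxy-4-(propan-2-yl)phenyl]acetic acid; 12 (2S)-2-(2,2-dimethylbut-3-en-1-yl)oxirane
Product: 16 (4R)-4-acetoxy-2-[6-formyl-2,3-dimethoxy-4-(propan-2-yl)phenyl]-6,6-dimethyloct-7-enoic acid (both C2 epimers), via dilithium enediolate 13 (not isolated), via dilithium alkoxide carboxylate 14 (not isolated), via acetoxy acid acetal 15 (not isolated)
Conditions: LDA (2.2 equiv), THF, −78 → 0 °C; 12, 0 → 40 °C; Ac2O (1.5 equiv), −78 → 0 °C; then 1 M HCl, THF, rt
Reagents that add atoms: acetic anhydride, CC(=O)OC(C)=O; water, O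
Why: Alkylation of an arylacetic acid dianion by a terminal epoxide at its unsubstituted carbon (C10–C1 bond, carbinol centre not involved), trapping of the γ-alkoxide as its acetate before the acid is set free so that no γ-lactone can form, and acetal hydrolysis in the work-up; C10 forms as a mixture, which is harmless because it becomes planar in step 7.

Step 7
Reactants: 16 (4R)-4-acetoxy-2-[6-formyl-2,3-dimethoxy-4-(propan-2-yl)phenyl]-6,6-dimethyloct-7-enoic acid
Product: 19 (2S,5S,7S,10R)-2-acetoxy-11,12-dimethoxy-7,20-epoxyabieta-8,11,13-trien-20-one, via 1-acetoxyisochroman-3-one 17 (not isolated), via 2-benzopyran-3-one 18 (not isolated)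
Conditions: Ac2O (20 equiv), toluene (0.005 M), 110 °C, sealed tube
Reagents that add atoms: none
Why: Heating the formyl acid in acetic anhydride closes the pseudo-acid lactol, acetylates it to 17 and expels acetic acid to give the o-quinoid 2-benzopyran-3-one 18, which is planar at C10 so that both epimers of 16 converge; 18 then adds its C7 and C10 termini across the tethered C5=C6 vinyl group in a concerted thermal intramolecular Diels–Alder reaction driven by the return of ring C to a benzene ring. The closest known reaction type is the intramolecular Diels–Alder addition of 2-benzopyran-3-ones, generated in this way from o-formylarylacetic acids, to unactivated alkenes held on C4 of the pyranone by a four-atom chain. Ring A closes as a six-membered ring through the new C10–C5 bond (type-1 mode, four-atom tether, chair-like), ring B closes through C6–C7, and the O–C20(=O) strap of the diene becomes the lactone bridge of the 2-oxabicyclo[2.2.2]octene. C7 and C10 are set together by suprafacial addition to the diene; C5 relative to C10 by the tether lying under the lactone strap and away from the C11 methoxy group (trans A/B fusion); and the absolute sense of all three by C2, whose acetoxy group sits equatorial in the chair-like tether because the axial alternative meets the axial C4 methyl group. The step needs trans ring fusion, π-facial selectivity and cycloaddition faster than dimerisation of 18; the peri methoxy group, the gem-dimethyl group (Thorpe–Ingold effect and 1,3-diaxial bias) and high dilution should secure these.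

Step 8
Reactants: 19 (2S,5S,7S,10R)-2-acetoxy-11,12-dimethoxy-7,20-epoxyabieta-8,11,13-trien-20-one
Product: 21 (2S,5S,7S,10R)-11,12-dimethoxy-7,20-epoxyabieta-8,11,13-trien-2-ol, via abietatriene-2,7,20-triol 20 (not isolated)
Conditions: LiAlH4, THF, 0 °C → reflux; then 2 M HCl (aq.), THF, rt
Reagents that add atoms: none
Why: Hydride reduction opens the lactone to the C7/C20 diol and removes the acetate, and dilute acid then ionises the C7 alcohol to a benzylic cation para to the C12 methoxy group, which the C20 hydroxyl recaptures on the β-face (the only face its tether reaches, so C7 stays S) to give the six-membered cyclic ether.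

Step 9
Reactants: 21 (2S,5S,7S,10R)-11,12-dimethoxy-7,20-epoxyabieta-8,11,13-trien-2-ol
Product: 22 (2S,5S,7S,10R)-11,12-dimethoxy-7,20-epoxyabieta-8,11,13-trien-2-yl acetate
Conditions: Ac2O, pyridine, DMAP (cat.), CH2Cl2, rt
Reagents that add atoms: acetic anhydride, CC(=O)OC(C)=O
Why: DMAP-catalysed acylation of the only free hydroxyl group, the equatorial secondary C2 alcohol, with retention.

Step 10
Reactants: 22 (2S,5S,7S,10R)-11,12-dimethoxy-7,20-epoxyabieta-8,11,13-trien-2-yl acetate
Product: 23 (2S,5S,7S,10R)-11,12-dihydroxy-7,20-epoxyabieta-8,11,13-trien-2-yl acetate (target)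
Conditions: BBr3 (3 equiv), CH2Cl2, −78 → −20 °C; then aq. NaHCO3, 0 °C
Reagents that add atoms: none
Why: Lewis-acid cleavage of the two vicinal aryl methyl ethers, which boron chelation between the catechol oxygens activates at a temperature where a secondary acetate is slow to cleave; should the C7–O bond ionise, the C20 oxygen should re-close the same ether on aqueous work-up because only the β-face is within reach.

**Compound list**
1 | 3-bromo-4,5-dimethoxybenzaldehyde | O=Cc1cc(Br)c(OC)c(OC)c1 | starting material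
2 | isopropylzinc bromide | CC(C)[Zn]Br | starting material
3 | 3,4-dimethoxy-5-(propan-2-yl)benzaldehyde | O=Cc1cc(C(C)C)c(OC)c(OC)c1 | intermediate
4 | 5-(dimethoxymethyl)-1,2-dimethoxy-3-(propan-2-yl)benzene | COC(OC)c1cc(C(C)C)c(OC)c(OC)c1 | intermediate
5 | oxirane | C1CO1 | starting material
6 | [6-(dimethoxymethyl)-2,3-dimethoxy-4-(propan-2-yl)phenyl]lithium | [Li]c1c(OC)c(OC)c(C(C)C)cc1C(OC)OC | intermediate
7 | 2-[6-(dimethoxymethyl)-2,3-dimethoxy-4-(propan-2-yl)phenyl]ethan-1-ol | OCCc1c(OC)c(OC)c(C(C)C)cc1C(OC)OC | intermediate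
8 | [6-(dimethoxymethyl)-2,3-dimethoxy-4-(propan-2-yl)phenyl]acetic acid | OC(=O)Cc1c(OC)c(OC)c(C(C)C)cc1C(OC)OC | intermediate
9 | (S)-epichlorohydrin, (2S)-2-(chloromethyl)oxirane | ClC[C@@H]1CO1 | starting material
10 | prenylmagnesium chloride (3-methylbut-2-en-1-ylmagnesium chloride) | CC(C)=CC[Mg]Cl | starting material
11 | (2S)-1-chloro-4,4-dimethylhex-5-en-2-ol | ClC[C@@H](O)CC(C)(C)C=C | intermediate
12 | (2S)-2-(2,2-dimethylbut-3-en-1-yl)oxirane | C=CC(C)(C)C[C@H]1CO1 | intermediate
13 | dilithium enediolate of 8 | [Li+].[Li+].[O-]C([O-])=Cc1c(OC)c(OC)c(C(C)C)cc1C(OC)OC | intermediate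
14 | dilithium (4R)-2-[6-(dimethoxymethyl)-2,3-dimethoxy-4-(propan-2-yl)phenyl]-6,6-dimethyl-4-oxidooct-7-enoate (C2 epimers) | [Li+].[Li+].[O-][C@@H](CC(C)(C)C=C)CC(C([O-])=O)c1c(OC)c(OC)c(C(C)C)cc1C(OC)OC | intermediate
15 | (4R)-4-acetoxy-2-[6-(dimethoxymethyl)-2,3-dimethoxy-4-(propan-2-yl)phenyl]-6,6-dimethyloct-7-enoic acid (C2 epimers) | CC(=O)O[C@@H](CC(C)(C)C=C)CC(C(=O)O)c1c(OC)c(OC)c(C(C)C)cc1C(OC)OC | intermediate
16 | (4R)-4-acetoxy-2-[6-formyl-2,3-dimethoxy-4-(propan-2-yl)phenyl]-6,6-dimethyloct-7-enoic acid (C2 epimers) | CC(=O)O[C@@H](CC(C)(C)C=C)CC(C(=O)O)c1c(OC)c(OC)c(C(C)C)cc1C=O | intermediate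
17 | 1-acetoxy-4-[(2R)-2-acetoxy-4,4-dimethylhex-5-en-1-yl]-5,6-dimethoxy-7-(propan-2-yl)isochroman-3-one (C1/C4 isomers) | CC(=O)O[C@@H](CC(C)(C)C=C)CC1C(=O)OC(OC(C)=O)c2cc(C(C)C)c(OC)c(OC)c12 | intermediate
18 | 4-[(2S)-2-acetoxy-4,4-dimethylhex-5-en-1-yl]-5,6-dimethoxy-7-(propan-2-yl)-3H-2-benzopyran-3-one | CC(=O)O[C@@H](CC(C)(C)C=C)CC1=C2C(OC)=C(OC)C(C(C)C)=CC2=COC1=O | intermediate
19 | (2S,5S,7S,10R)-2-acetoxy-11,12-dimethoxy-7,20-epoxyabieta-8,11,13-trien-20-one (2α-acetoxycarnosol dimethyl ether) | CC(=O)O[C@H]1CC(C)(C)[C@@H]2C[C@@H]3OC(=O)[C@@]2(C1)c1c3cc(C(C)C)c(OC)c1OC | intermediate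
20 | (2S,5S,7S,10R)-11,12-dimethoxyabieta-8,11,13-triene-2,7,20-triol | O[C@H]1CC(C)(C)[C@@H]2C[C@H](O)c3cc(C(C)C)c(OC)c(OC)c3[C@@]2(CO)C1 | intermediate
21 | (2S,5S,7S,10R)-11,12-dimethoxy-7,20-epoxyabieta-8,11,13-trien-2-ol | O[C@H]1CC(C)(C)[C@@H]2C[C@@H]3OC[C@@]2(C1)c1c3cc(C(C)C)c(OC)c1OC | intermediate
22 | (2S,5S,7S,10R)-11,12-dimethoxy-7,20-epoxyabieta-8,11,13-trien-2-yl acetate | CC(=O)O[C@H]1CC(C)(C)[C@@H]2C[C@@H]3OC[C@@]2(C1)c1c3cc(C(C)C)c(OC)c1OC | intermediate
23 | (2S,5S,7S,10R)-11,12-dihydroxy-7,20-epoxyabieta-8,11,13-trien-2-yl acetate (CNP0485560.1) | CC(=O)O[C@H]1CC(C)(C)[C@@H]2C[C@@H]3OC[C@@]2(C1)c1c3cc(C(C)C)c(O)c1O | target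

**Step count**
Total: 10 steps. Longest linear sequence: 9 steps (steps 1–4 and 6–10); step 5 makes the side-chain epoxide.

**The three steps most likely to fail**

Step 7. The o-quinoid diene 18 may dimerise or polymerise faster than it adds to the unactivated vinyl group next to the quaternary C4, or the tether may fold under the benzo ring and give the cis-fused isomer. The fallback activates and steers the dienophile with a sulfonyl group. It sets out from 15, which is isolated by leaving out the acid treatment at the end of step 6. Cleavage of the vinyl group (OsO4 cat., NaIO4, 2,6-lutidine, dioxane/H2O) should give the non-enolisable aldehyde F1. A Horner–Wadsworth–Emmons reaction with diethyl [(phenylsulfonyl)methyl]phosphonate (LiHMDS, THF) should give the (E)-vinyl sulfone F2, and 1 M HCl in THF should free the formyl acid F3. Heating F3 in Ac2O/toluene at 80 °C should give the sulfonyl adduct F4 by a normal-demand cycloaddition: the sulfonyl group takes the endo position under the benzo ring, so the E geometry places the tether under the lactone strap (trans fusion). Reductive desulfonylation (Na/Hg, Na2HPO4, MeOH/THF, −20 °C) is expected to expel the antiperiplanar C7 carboxylate (Julia-type elimination) and give the Δ6-ene acid F5. TsOH in CH2Cl2 should then re-close F5 to 19 by protonation at C6 and capture of the C7 benzylic cation by the C20 acid; the route continues with step 8.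

Step 6. The hindered dianion may open the epoxide slowly, or the γ-alkoxide may be acetylated incompletely so that the hydroxy acid lactonises in the work-up. The fallback lets the lactone form on purpose and sets out from 8 and 12. The opening is run as before but quenched at pH 4–5, which should give the lactone F6. KOH (1 equiv, MeOH/H2O) and then allyl bromide in DMF should give the hydroxy allyl ester F7, which is acetylated in the same pot (Ac2O, pyridine, DMAP) to the acetoxy allyl ester F8. Pd(PPh3)4 (cat.) and morpholine in THF should remove the allyl group under neutral conditions and give 15, where the fallback returns to the route (acid hydrolysis to 16 as in step 6).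

Step 10. The Lewis acid may cleave the C2 acetate or open the doubly activated benzylic ether before both methyl groups are gone. The fallback demethylates before the ether exists and sets out from 19. BBr3 (CH2Cl2, −78 → 0 °C) on the lactone should give 2α-acetoxycarnosol F9. LiAlH4 (excess, THF) followed by the acidic work-up of step 8 should give, by way of the pentol F10 (not isolated), 2α-hydroxy-20-deoxocarnosol F11. Ac2O/pyridine should give the triacetate F12, and NH4OAc in aqueous MeOH should cleave only the two aryl acetates and give 23.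

**Further compounds**
F1 | step 7 | (4R)-4-acetoxy-2-[6-(dimethoxymethyl)-2,3-dimethoxy-4-(propan-2-yl)phenyl]-6,6-dimethyl-7-oxoheptanoic acid | CC(=O)O[C@@H](CC(C)(C)C=O)CC(C(=O)O)c1c(OC)c(OC)c(C(C)C)cc1C(OC)OC
F2 | step 7 | (4R,7E)-4-acetoxy-2-[6-(dimethoxymethyl)-2,3-dimethoxy-4-(propan-2-yl)phenyl]-6,6-dimethyl-8-(phenylsulfonyl)oct-7-enoic acid | CC(=O)O[C@@H](CC(C)(C)/C=C/S(=O)(=O)c2ccccc2)CC(C(=O)O)c1c(OC)c(OC)c(C(C)C)cc1C(OC)OC
F3 | step 7 | (4R,7E)-4-acetoxy-2-[6-formyl-2,3-dimethoxy-4-(propan-2-yl)phenyl]-6,6-dimethyl-8-(phenylsulfonyl)oct-7-enoic acid | CC(=O)O[C@@H](CC(C)(C)/C=C/S(=O)(=O)c2ccccc2)CC(C(=O)O)c1c(OC)c(OC)c(C(C)C)cc1C=O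
F4 | step 7 | 2α-acetoxy-11,12-dimethoxy-6α-(phenylsulfonyl)-7,20-epoxyabieta-8,11,13-trien-20-one | CC(=O)O[C@H]1CC(C)(C)[C@@H]2[C@@H](S(=O)(=O)c4ccccc4)[C@@H]3OC(=O)[C@@]2(C1)c1c3cc(C(C)C)c(OC)c1OC
F5 | step 7 | 2α-acetoxy-11,12-dimethoxyabieta-6,8,11,13-tetraen-20-oic acid | CC(=O)O[C@H]1CC(C)(C)[C@@H]2C=Cc3cc(C(C)C)c(OC)c(OC)c3[C@@]2(C(=O)O)C1
F6 | step 6 | (5R)-3-[6-(dimethoxymethyl)-2,3-dimethoxy-4-(propan-2-yl)phenyl]-5-(2,2-dimethylbut-3-en-1-yl)oxolan-2-one (C3 epimers) | O=C1O[C@@H](CC(C)(C)C=C)CC1c2c(OC)c(OC)c(C(C)C)cc2C(OC)OC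
F7 | step 6 | prop-2-en-1-yl (4R)-2-[6-(dimethoxymethyl)-2,3-dimethoxy-4-(propan-2-yl)phenyl]-4-hydroxy-6,6-dimethyloct-7-enoate | O[C@@H](CC(C)(C)C=C)CC(C(=O)OCC=C)c1c(OC)c(OC)c(C(C)C)cc1C(OC)OC
F8 | step 6 | prop-2-en-1-yl (4R)-4-acetoxy-2-[6-(dimethoxymethyl)-2,3-dimethoxy-4-(propan-2-yl)phenyl]-6,6-dimethyloct-7-enoate | CC(=O)O[C@@H](CC(C)(C)C=C)CC(C(=O)OCC=C)c1c(OC)c(OC)c(C(C)C)cc1C(OC)OC
F9 | step 10 | (2S,5S,7S,10R)-2-acetoxy-11,12-dihydroxy-7,20-epoxyabieta-8,11,13-trien-20-one (2α-acetoxycarnosol) | CC(=O)O[C@H]1CC(C)(C)[C@@H]2C[C@@H]3OC(=O)[C@@]2(C1)c1c3cc(C(C)C)c(O)c1O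
F10 | step 10 | (2S,5S,7S,10R)-abieta-8,11,13-triene-2,7,11,12,20-pentol | O[C@H]1CC(C)(C)[C@@H]2C[C@H](O)c3cc(C(C)C)c(O)c(O)c3[C@@]2(CO)C1
F11 | step 10 | (2S,5S,7S,10R)-7,20-epoxyabieta-8,11,13-triene-2,11,12-triol (2α-hydroxy-20-deoxocarnosol) | O[C@H]1CC(C)(C)[C@@H]2C[C@@H]3OC[C@@]2(C1)c1c3cc(C(C)C)c(O)c1O
F12 | step 10 | (2S,5S,7S,10R)-7,20-epoxyabieta-8,11,13-triene-2,11,12-triyl triacetate | CC(=O)O[C@H]1CC(C)(C)[C@@H]2C[C@@H]3OC[C@@]2(C1)c1c3cc(C(C)C)c(OC(C)=O)c1OC(C)=O
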